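**Plan**

Retrosynthesis: the two benzylic bonds are cut first, C1–C8a of the tetralin (aryl C–C) and O1–C5 of the oxolane (C–O), which leads both ring systems back to one biaryl bis-tetraol; then the 5,5'-biaryl bond; then, in each half, the benzyl C–C and the C–OH bond of the tertiary carbinol and the aldol C–C bond to the aryl aldehyde.
Forward: an Evans aldol/lactonisation gives one bromoaryl lactone acid, which is benzylated with a vanillyl or an isovanillyl bromide and hydroxylated; the two lactone acids are joined by borylation/Suzuki coupling and reduced; one acid treatment then closes the tetralin in one half and the oxolane in the other; detosylation and hydrogenolysis end the route.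
Enabling feature: each carbinol carbon is benzylic to a biaryl ring with oxygen para to it, so acid turns it into a p-alkoxybenzyl cation. In the vanillyl half, C6 of the benzyl ring (para to OMe) closes the six-membered carbocycle; in the isovanillyl half the corresponding ring carbons are para and ortho to a tosyloxy group and stay inert, so the primary hydroxyl closes the oxolane.
Stereochemistry: the oxazolidinone fixes the CH(CH2OH) carbon of both halves; the tertiary carbinol is set by enolate hydroxylation anti to the neighbouring carboxylate; both benzylic centres are erased at the cation stage and re-set in step 14 (1,2-trans in the tetralin, aryl trans to CH2OH in the oxolane).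

Key step: step 14

Remark: the benzylic carbinol configuration of 19–21 is drawn as it comes from the aldol step, but it is taken to be without consequence, because both centres pass through planar cations in step 14.

**Route**

Step 1
Reactants: 1 (4S)-4-benzyl-1,3-oxazolidin-2-one; 2 methyl 4-chloro-4-oxobutanoate
Product: 3 methyl 4-[(4S)-4-benzyl-2-oxo-1,3-oxazolidin-3-yl]-4-oxobutanoate
Conditions: n-BuLi, THF, −78 °C; then 2, −78 → 0 °C
Reagents that add atoms: none
Why: N-acylation of the lithiated oxazolidinone by the acid chloride, which reacts far faster than the methyl ester; no stereocentre is formed.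

Step 2
Reactants: 4 5-bromovanillin (3-bromo-4-hydroxy-5-methoxybenzaldehyde)
Product: 5 4-(benzyloxy)-3-bromo-5-methoxybenzaldehyde
Conditions: BnBr, K2CO3, DMF, 50 °C
Reagents that add atoms: benzyl bromide, BrCc1ccccc1
Why: Williamson ether synthesis on the potassium phenoxide; aldehyde and aryl bromide are inert to these conditions.

Step 3
Reactants: 3 methyl 4-[(4S)-4-benzyl-2-oxo-1,3-oxazolidin-3-yl]-4-oxobutanoate; 5 4-(benzyloxy)-3-bromo-5-methoxybenzaldehyde
Product: 7 2,3-trans lactone imide (4S)-4-benzyl-3-{[(2S,3S)-2-[4-(benzyloxy)-3-bromo-5-methoxyphenyl]-5-oxooxolan-3-yl]carbonyl}-1,3-oxazolidin-2-one, via syn-aldol adduct 6 (not isolated)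
Conditions: 3, Bu2BOTf, i-Pr2NEt, CH2Cl2, −78 → 0 °C; 5, −78 → 0 °C; pH 7 buffer, MeOH, H2O2; then PPTS (cat.), PhMe, 60 °C
Reagents that add atoms: none
Why: Evans syn-aldol addition followed by lactonisation: Bu2BOTf enolises only the imide α-CH2, the (Z)-boron enolate adds to the aldehyde through a closed chair transition state on the face away from the benzyl group of the auxiliary, which sets the future CH(CH2OH) carbon (S) and the carbinol carbon syn to it, and the γ-hydroxy methyl ester then closes to the 2,3-trans γ-lactone under mild acid.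

Step 4
Reactants: 7 2,3-trans lactone imide
Product: 8 (2S,3S)-2-[4-(benzyloxy)-3-bromo-5-methoxyphenyl]-5-oxooxolane-3-carboxylic acid
Conditions: LiOH, H2O2, THF–H2O, 0 °C; Na2SO3; HCl to pH 2
Reagents that add atoms: hydrogen peroxide (as LiOOH), OO
Why: Hydroperoxide cleavage of the imide: LiOOH attacks the exocyclic acyl carbon selectively, the peracid is reduced by sulfite, any lactone opened by hydroxide recloses on acidification, and the stereocentres are untouched (auxiliary 1 is recovered).

Step 5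
Reactants: 9 4-(benzyloxy)-3-methoxybenzyl alcohol
Product: 10 4-(benzyloxy)-3-methoxybenzyl bromide
Conditions: PBr3, Et2O, 0 °C
Reagents that add atoms: phosphorus tribromide, BrP(Br)Br
Why: Bromide displaces the phosphite ester of the benzylic alcohol (SN2); the electron-rich bromide is used at once.

Step 6
Reactants: 8 (2S,3S)-lactone acid; 10 4-(benzyloxy)-3-methoxybenzyl bromide
Product: 11 (2S,3S,4S)-4-[4-(benzyloxy)-3-methoxybenzyl]-2-[4-(benzyloxy)-3-bromo-5-methoxyphenyl]-5-oxooxolane-3-carboxylic acid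
Conditions: NaN(SiMe3)2 (2.2 equiv), THF, −78 °C; 10, −78 → −40 °C; aq. HCl
Reagents that add atoms: none
Why: Alkylation of the dianion (carboxylate plus lactone enolate): the carboxylate keeps the base away from the CH next to it, so no eliminative opening of the lactone occurs, and the benzyl bromide should enter anti to the carboxylate, although the configuration of this carbon is erased again in step 7.

Step 7
Reactants: 11 (2S,3S,4S)-4-benzylated lactone acid
Product: 12 (2S,3R,4S)-4-[4-(benzyloxy)-3-methoxybenzyl]-2-[4-(benzyloxy)-3-bromo-5-methoxyphenyl]-4-hydroxy-5-oxooxolane-3-carboxylic acid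
Conditions: KN(SiMe3)2 (2.5 equiv), THF, −78 °C; 2-(phenylsulfonyl)-3-phenyloxaziridine, −78 °C; aq. HCl
Reagents that add atoms: 2-(phenylsulfonyl)-3-phenyloxaziridine, O=S(=O)(c1ccccc1)N1OC1c1ccccc1
Why: Enolate hydroxylation with an N-sulfonyloxaziridine: the planar enolate takes up electrophilic oxygen on the face anti to the neighbouring C3 carboxylate, which places the hydroxyl trans and the benzyl group cis to the carboxyl and so sets the tertiary carbinol centre (4S).

Step 8
Reactants: 13 3-hydroxy-4-methoxybenzyl alcohol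
Product: 14 5-(hydroxymethyl)-2-methoxyphenyl 4-methylbenzenesulfonate
Conditions: TsCl, K2CO3, acetone, rt
Reagents that add atoms: 4-methylbenzenesulfonyl chloride, Cc1ccc(S(Cl)(=O)=O)cc1
Why: Chemoselective O-sulfonylation of the phenoxide (K2CO3 does not deprotonate the benzylic alcohol); the tosyl group turns the ring oxygen into an acceptor and survives base, hydride and acid.

Step 9
Reactants: 14 5-(hydroxymethyl)-2-methoxyphenyl 4-methylbenzenesulfonate
Product: 15 5-(bromomethyl)-2-methoxyphenyl 4-methylbenzenesulfonate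
Conditions: PBr3, CH2Cl2, 0 °C
Reagents that add atoms: phosphorus tribromide, BrP(Br)Br
Why: Bromide displaces the phosphite ester of the benzylic alcohol (SN2); the aryl sulfonate is inert.

Step 10
Reactants: 8 (2S,3S)-lactone acid; 15 5-(bromomethyl)-2-methoxyphenyl 4-methylbenzenesulfonate
Product: 16 (2S,3S,4S)-2-[4-(benzyloxy)-3-bromo-5-methoxyphenyl]-4-[4-methoxy-3-(tosyloxy)benzyl]-5-oxooxolane-3-carboxylic acid
Conditions: NaN(SiMe3)2 (2.2 equiv), THF, −78 °C; 15, −78 → −40 °C; aq. HCl
Reagents that add atoms: none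
Why: Dianion alkylation as in step 6; the aryl sulfonate is not attacked by the amide base or the enolate at this temperature.

Step 11
Reactants: 16 (2S,3S,4S)-4-benzylated lactone acid of the isovanillyl series
Product: 17 (2S,3R,4S)-2-[4-(benzyloxy)-3-bromo-5-methoxyphenyl]-4-hydroxy-4-[4-methoxy-3-(tosyloxy)benzyl]-5-oxooxolane-3-carboxylic acid
Conditions: KN(SiMe3)2 (2.5 equiv), THF, −78 °C; 2-(phenylsulfonyl)-3-phenyloxaziridine, −78 °C; aq. HCl
Reagents that add atoms: 2-(phenylsulfonyl)-3-phenyloxaziridine, O=S(=O)(c1ccccc1)N1OC1c1ccccc1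
Why: Enolate hydroxylation as in step 7, oxygen entering anti to the C3 carboxylate to set the (4S) tertiary carbinol.

Step 12
Reactants: 17 hydroxy lactone acid of the isovanillyl series; 12 hydroxy lactone acid of the vanillyl series
Product: 19 biaryl bis(lactone acid) in which C3 of a 6,6'-bis(benzyloxy)-5,5'-dimethoxybiphenyl carries the lactone acid unit of 12 and C3' that of 17, via pinacol boronate 18 (not isolated)
Conditions: 17, B2pin2, KOAc, PdCl2(dppf) (cat.), 1,4-dioxane, 90 °C; then 12, aq. K3PO4, 90 °C; HCl to pH 2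
Reagents that add atoms: none
Why: One-pot Miyaura borylation and Suzuki–Miyaura cross-coupling: zerovalent palladium with this ligand inserts into C–Br far faster than into the aryl sulfonate C–O bond, the carboxylates and tertiary hydroxyls are spectators, and no stereocentre that matters is touched (a lactone opened by the base recloses on acidification).

Step 13
Reactants: 19 biaryl bis(lactone acid)
Product: 20 biaryl bis-tetraol (octaol), each biphenyl C3/C3' carrying a (1S,2R,3S)-3-(arylmethyl)-1,3,4-trihydroxy-2-(hydroxymethyl)butyl chain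
Conditions: BH3·SMe2, THF, 0 °C → rt; then LiBH4, THF–MeOH, 0 → 40 °C; MeOH, aq. NH4Cl
Reagents that add atoms: none
Why: Borane reduces the two carboxylic acids and LiBH4 opens the two lactones to diols; neither reagent attacks the aryl sulfonate or the benzyl ethers, and no stereocentre is affected.

Step 14
Reactants: 20 biaryl bis-tetraol
Product: 22 tri-O-benzyl mono-O-tosyl derivative of the target (oxolane on one biaryl ring and aryltetralin on the other), via bis-oxolane 21 (not isolated)
Conditions: TsOH·H2O (20 mol %), (CF3)2CHOH–CH2Cl2 1:1, 5 mM, 0 °C → rt; Et3N quench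
Reagents that add atoms: none
Why: The acid ionises both benzylic carbinols to 4-benzyloxy-3-methoxybenzyl cations (the O-alkyl counterpart of a p-quinone methide); each is first captured reversibly by the primary hydroxyl on the neighbouring quaternary carbon (bis-oxolane 21), and in the vanillyl half the re-formed cation is then attacked irreversibly by C6 of the benzyl ring (para to its methoxy group), which makes the bond from the diaryl-methine carbon C1 to ring carbon C8a of the tetralin and rearomatises. The closest known reaction type is the acid-induced isomerisation of 2-aryl-4-benzyloxolane lignans of the olivil type to 1-aryltetralins, an intramolecular dehydrative Friedel–Crafts alkylation. The tetralin ring closes 6-exo-trig with respect to the cationic carbon and its exocyclic aryl bond (6-endo with respect to the attacking arene π bond), the oxolane ring by 5-exo-trig O-attack on the same kind of cation. At C1 of the tetralin the aryl group takes the pseudo-equatorial place trans to the C2 hydroxymethyl group in a half-chair transition state (control by the existing C2 and C3 centres), and at C5 of the oxolane reversible ionisation lets the aryl group settle trans to the C4 hydroxymethyl group (thermodynamic control), so the carbinol configuration of 20 does not matter. The selectivity needed is C-capture in one half and O-capture in the other, and it is written into the two benzyl rings: the vanillyl ring closes at a carbon para to OMe, activated whatever the phenol oxygen carries, whereas in the isovanillyl ring the two carbons ortho to the CH2 group are para and ortho to the tosyloxy group and lose their activation, so that half stays at the oxolane. High dilution suppresses intermolecular capture, and the catalytic, non-acylating acid in (CF3)2CHOH ionises only the p-alkoxybenzylic C–O bonds, not the tertiary or primary ones.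

Step 15
Reactants: 22 tri-O-benzyl mono-O-tosyl derivative of the target
Product: 23 tri-O-benzyl ether of the target (free 3-hydroxy-4-methoxybenzyl group)
Conditions: KOH, 1,4-dioxane–H2O, 80 °C, Ar; aq. NH4Cl
Reagents that add atoms: none
Why: Hydroxide attacks sulfur of the aryl sulfonate (S–O cleavage, alcohol-free medium so that no alkyl tosylate can re-alkylate the phenoxide); the other three phenols are still benzylated, so no phenoxide-driven opening of the 2-aryloxolane can occur.

Step 16
Reactants: 23 tri-O-benzyl ether of the target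
Product: 24 CNP0252244.1 (target)
Conditions: H2 (1 atm), Pd/C, EtOAc–MeOH, rt
Reagents that add atoms: none
Why: Hydrogenolysis of the three aryl benzyl ethers, which under neutral conditions at one atmosphere is faster than cleavage of the benzylic C–O bond of the 2-aryloxolane, so the reaction is stopped after uptake of three equivalents of hydrogen.

**Compound list**

1 | (4S)-4-benzyl-1,3-oxazolidin-2-one | O=C1OC[C@H](Cc2ccccc2)N1 | starting material
2 | methyl 4-chloro-4-oxobutanoate | COC(=O)CCC(Cl)=O | starting material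
3 | methyl 4-[(4S)-4-benzyl-2-oxo-1,3-oxazolidin-3-yl]-4-oxobutanoate | COC(=O)CCC(=O)N1[C@@H](Cc2ccccc2)COC1=O | intermediate
4 | 5-bromovanillin (3-bromo-4-hydroxy-5-methoxybenzaldehyde) | COc1cc(C=O)cc(Br)c1O | starting material
5 | 4-(benzyloxy)-3-bromo-5-methoxybenzaldehyde | COc1cc(C=O)cc(Br)c1OCc1ccccc1 | intermediate
6 | syn-aldol adduct, methyl (3S,4S)-4-[4-(benzyloxy)-3-bromo-5-methoxyphenyl]-3-{[(4S)-4-benzyl-2-oxo-1,3-oxazolidin-3-yl]carbonyl}-4-hydroxybutanoate | O[C@H](c1cc(OC)c(OCc2ccccc2)c(Br)c1)[C@H](CC(=O)OC)C(=O)N1[C@@H](Cc2ccccc2)COC1=O | intermediate (not isolated)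
7 | (4S)-4-benzyl-3-{[(2S,3S)-2-[4-(benzyloxy)-3-bromo-5-methoxyphenyl]-5-oxooxolan-3-yl]carbonyl}-1,3-oxazolidin-2-one (2,3-trans lactone) | O=C1C[C@H](C(=O)N2[C@@H](Cc3ccccc3)COC2=O)[C@@H](c2cc(OC)c(OCc3ccccc3)c(Br)c2)O1 | intermediate
8 | (2S,3S)-2-[4-(benzyloxy)-3-bromo-5-methoxyphenyl]-5-oxooxolane-3-carboxylic acid | O=C1C[C@H](C(=O)O)[C@@H](c2cc(OC)c(OCc3ccccc3)c(Br)c2)O1 | intermediate
9 | 4-(benzyloxy)-3-methoxybenzyl alcohol | COc1cc(CO)ccc1OCc1ccccc1 | starting material
10 | 4-(benzyloxy)-3-methoxybenzyl bromide | COc1cc(CBr)ccc1OCc1ccccc1 | intermediate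
11 | (2S,3S,4S)-4-[4-(benzyloxy)-3-methoxybenzyl]-2-[4-(benzyloxy)-3-bromo-5-methoxyphenyl]-5-oxooxolane-3-carboxylic acid (all-trans) | O=C1[C@@H](Cc2ccc(OCc3ccccc3)c(OC)c2)[C@H](C(=O)O)[C@@H](c2cc(OC)c(OCc3ccccc3)c(Br)c2)O1 | intermediate
12 | (2S,3R,4S)-4-[4-(benzyloxy)-3-methoxybenzyl]-2-[4-(benzyloxy)-3-bromo-5-methoxyphenyl]-4-hydroxy-5-oxooxolane-3-carboxylic acid (OH trans, benzyl cis to CO2H) | O=C1[C@](O)(Cc2ccc(OCc3ccccc3)c(OC)c2)[C@H](C(=O)O)[C@@H](c2cc(OC)c(OCc3ccccc3)c(Br)c2)O1 | intermediate
13 | 3-hydroxy-4-methoxybenzyl alcohol | COc1ccc(CO)cc1O | starting material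
14 | 5-(hydroxymethyl)-2-methoxyphenyl 4-methylbenzenesulfonate | COc1ccc(CO)cc1OS(=O)(=O)c1ccc(C)cc1 | intermediate
15 | 5-(bromomethyl)-2-methoxyphenyl 4-methylbenzenesulfonate | COc1ccc(CBr)cc1OS(=O)(=O)c1ccc(C)cc1 | intermediate
16 | (2S,3S,4S)-2-[4-(benzyloxy)-3-bromo-5-methoxyphenyl]-4-[4-methoxy-3-(tosyloxy)benzyl]-5-oxooxolane-3-carboxylic acid | O=C1[C@@H](Cc2ccc(OC)c(OS(=O)(=O)c3ccc(C)cc3)c2)[C@H](C(=O)O)[C@@H](c2cc(OC)c(OCc3ccccc3)c(Br)c2)O1 | intermediate
17 | (2S,3R,4S)-2-[4-(benzyloxy)-3-bromo-5-methoxyphenyl]-4-hydroxy-4-[4-methoxy-3-(tosyloxy)benzyl]-5-oxooxolane-3-carboxylic acid | O=C1[C@](O)(Cc2ccc(OC)c(OS(=O)(=O)c3ccc(C)cc3)c2)[C@H](C(=O)O)[C@@H](c2cc(OC)c(OCc3ccccc3)c(Br)c2)O1 | intermediate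
18 | pinacol boronate of 17 (4,4,5,5-tetramethyl-1,3,2-dioxaborolan-2-yl in place of Br) | O=C1[C@](O)(Cc2ccc(OC)c(OS(=O)(=O)c3ccc(C)cc3)c2)[C@H](C(=O)O)[C@@H](c2cc(OC)c(OCc3ccccc3)c(B3OC(C)(C)C(C)(C)O3)c2)O1 | intermediate (not isolated)
19 | biaryl bis(lactone acid): 6,6'-bis(benzyloxy)-5,5'-dimethoxybiphenyl with the (2S,3R,4S)-lactone acid of 12 on C3 and that of 17 on C3' | O=C1[C@](O)(Cc2ccc(OCc3ccccc3)c(OC)c2)[C@H](C(=O)O)[C@@H](c2cc(OC)c(OCc3ccccc3)c(c2)-c2cc(cc(OC)c2OCc2ccccc2)[C@H]2OC(=O)[C@](O)(Cc3ccc(OC)c(OS(=O)(=O)c4ccc(C)cc4)c3)[C@@H]2C(=O)O)O1 | intermediate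
20 | biaryl bis-tetraol: the same biphenyl with two (1S,2R,3S)-1,3,4-trihydroxy-2-(hydroxymethyl)butyl chains, C3 of one bearing 4-(benzyloxy)-3-methoxybenzyl and of the other 4-methoxy-3-(tosyloxy)benzyl | OC[C@](O)(Cc1ccc(OCc2ccccc2)c(OC)c1)[C@H](CO)[C@H](O)c1cc(OC)c(OCc2ccccc2)c(c1)-c1cc(cc(OC)c1OCc1ccccc1)[C@@H](O)[C@@H](CO)[C@](O)(CO)Cc1ccc(OC)c(OS(=O)(=O)c2ccc(C)cc2)c1 | intermediate
21 | bis-oxolane: the same biphenyl with two (3S,4R,5S)-3-(arylmethyl)-3-hydroxy-4-(hydroxymethyl)oxolan-5-yl groups | COc1ccc(C[C@@]2(O)CO[C@H](c3cc(OC)c(OCc4ccccc4)c(-c4cc([C@H]5OC[C@](O)(Cc6ccc(OCc7ccccc7)c(OC)c6)[C@@H]5CO)cc(OC)c4OCc4ccccc4)c3)[C@H]2CO)cc1OS(=O)(=O)c1ccc(C)cc1 | intermediate (not isolated)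
22 | tri-O-benzyl mono-O-tosyl target: biphenyl bearing the (3S,4R,5S)-oxolane with the 4-methoxy-3-(tosyloxy)benzyl group and the (1S,2S,3S)-1-aryl-7-(benzyloxy)-3-hydroxy-2,3-bis(hydroxymethyl)-6-methoxytetralin | COc1ccc(C[C@@]2(O)CO[C@H](c3cc(OC)c(OCc4ccccc4)c(-c4cc([C@H]5c6cc(OCc7ccccc7)c(OC)cc6C[C@@](O)(CO)[C@@H]5CO)cc(OC)c4OCc4ccccc4)c3)[C@H]2CO)cc1OS(=O)(=O)c1ccc(C)cc1 | intermediate
23 | tri-O-benzyl ether of the target (two biaryl phenols and the tetralin phenol benzylated) | COc1ccc(C[C@@]2(O)CO[C@H](c3cc(OC)c(OCc4ccccc4)c(-c4cc([C@H]5c6cc(OCc7ccccc7)c(OC)cc6C[C@@](O)(CO)[C@@H]5CO)cc(OC)c4OCc4ccccc4)c3)[C@H]2CO)cc1O | intermediate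
24 | CNP0252244.1 | COc1ccc(C[C@@]2(O)CO[C@H](c3cc(OC)c(O)c(-c4cc([C@H]5c6cc(O)c(OC)cc6C[C@@](O)(CO)[C@@H]5CO)cc(OC)c4O)c3)[C@H]2CO)cc1O | target

**Step count and risks**

Total steps: 16. Longest linear sequence: 10 steps (1, 3, 4, 10, 11, 12, 13, 14, 15, 16).

Step 14. What may go wrong is loss of the differentiation between the two halves (slow C-alkylation or ipso attack at the tosylated ring while the oxolane keeps re-ionising), elimination from the cation with scrambling of the neighbouring CH(CH2OH) centre, or intermolecular capture. The fallback separates the two ring closures and places them before the union, so that each half meets its own acid treatment; it sets out from 12 and 17 and comes back at 22. Acid 12 would be reduced as in step 13 to the bromo tetraol F1 and cyclised with the same acid to the bromo aryltetralin F2. Acid 17 would be reduced to the bromo tetraol F3 and closed under the mildest acid that forms the ring to the bromo oxolane F4. Miyaura borylation of F4 (B2pin2, KOAc, PdCl2(dppf)) would give the pinacol boronate F5, and Suzuki–Miyaura coupling of F5 with F2 (PdCl2(dppf), aq. K3PO4) would give 22.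

Step 12. What may go wrong is slow transmetalation and protodeboronation at the position next to the benzyloxy group, homocoupling of either partner, or interference by the free carboxylates. The fallback forms the biaryl bond first by oxidative phenol coupling; it sets out from 3 (with commercial vanillin) and comes back at 19. Vanillin would be dimerised (FeSO4, Na2S2O8, water, 50 °C) to 5,5'-bivanillin F6 and benzylated (BnBr, K2CO3) to the dibenzyl ether F7. A twofold aldol addition with 3 under the conditions of step 3 would give the bis-adduct F8 and from it the bis-lactone F9, and cleavage of both auxiliaries as in step 4 the diacid F10. Its tetra-anion would be alkylated with a 1:1 mixture of 10 and 15, and the mixed product F11 separated from the two symmetric ones (a statistical step). Twofold hydroxylation as in step 7 would give 19.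

Step 7 (step 11 shares the risk). What may go wrong is poor facial selectivity in the oxidation of the hindered, fully substituted enolate (the 2-aryl group lies on the face that must be attacked) or capture of the enolate by the sulfonyl imine that the oxidant leaves behind. The fallback reverses the order of C–O and C–C bond formation at this carbon; it sets out from 8 and comes back at 12 (and at 17).
- Acid 8 would be carboxylated with MeOMgOCO2Me (DMF, 130 °C) to the malonic acid F12 and methylenated with decarboxylation (aq. HCHO, PhNHMe, NaOAc, AcOH) to the α-methylene lactone F13.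
- Epoxidation with dimethyldioxirane on the face anti to the carboxyl group would give the spiro-epoxide F14.
- Opening at the CH2 terminus with the cuprate from the aryl Grignard reagent F15 (from commercial 1-(benzyloxy)-4-bromo-2-methoxybenzene and Mg; CuI, THF, −30 °C) would give 12.
- For the other series, commercial 5-bromo-2-methoxyphenol would be tosylated to the aryl bromide F17, converted with i-PrMgCl·LiCl into the aryl Grignard reagent F16, and used with CuI on F14 to give 17.

Further compounds
F1 | step 14 | bromo tetraol from 12, (1S,2R,3S)-1-[4-(benzyloxy)-3-bromo-5-methoxyphenyl]-3-[4-(benzyloxy)-3-methoxybenzyl]-2-(hydroxymethyl)butane-1,3,4-triol | OC[C@](O)(Cc1ccc(OCc2ccccc2)c(OC)c1)[C@H](CO)[C@H](O)c1cc(OC)c(OCc2ccccc2)c(Br)c1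
F2 | step 14 | bromo aryltetralin, (1S,2S,3S)-7-(benzyloxy)-1-[4-(benzyloxy)-3-bromo-5-methoxyphenyl]-3-hydroxy-2,3-bis(hydroxymethyl)-6-methoxytetralin | COc1cc(cc(Br)c1OCc1ccccc1)[C@H]1c2cc(OCc3ccccc3)c(OC)cc2C[C@@](O)(CO)[C@@H]1CO
F3 | step 14 | bromo tetraol from 17 | OC[C@](O)(Cc1ccc(OC)c(OS(=O)(=O)c2ccc(C)cc2)c1)[C@H](CO)[C@H](O)c1cc(OC)c(OCc2ccccc2)c(Br)c1
F4 | step 14 | bromo oxolane, (3S,4R,5S)-5-[4-(benzyloxy)-3-bromo-5-methoxyphenyl]-4-(hydroxymethyl)-3-[4-methoxy-3-(tosyloxy)benzyl]oxolan-3-ol | COc1ccc(C[C@@]2(O)CO[C@H](c3cc(OC)c(OCc4ccccc4)c(Br)c3)[C@H]2CO)cc1OS(=O)(=O)c1ccc(C)cc1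
F5 | step 14 | pinacol boronate of F4 | COc1ccc(C[C@@]2(O)CO[C@H](c3cc(OC)c(OCc4ccccc4)c(B4OC(C)(C)C(C)(C)O4)c3)[C@H]2CO)cc1OS(=O)(=O)c1ccc(C)cc1
F6 | step 12 | 5,5'-bivanillin (6,6'-dihydroxy-5,5'-dimethoxybiphenyl-3,3'-dicarbaldehyde) | COc1cc(C=O)cc(c1O)-c1cc(C=O)cc(OC)c1O
F7 | step 12 | 6,6'-bis(benzyloxy)-5,5'-dimethoxybiphenyl-3,3'-dicarbaldehyde | COc1cc(C=O)cc(c1OCc1ccccc1)-c1cc(C=O)cc(OC)c1OCc1ccccc1
F8 | step 12 | twofold syn-aldol adduct of F7 and 3 | COC(=O)C[C@H](C(=O)N1[C@@H](Cc2ccccc2)COC1=O)[C@H](O)c1cc(OC)c(OCc2ccccc2)c(c1)-c1cc(cc(OC)c1OCc1ccccc1)[C@@H](O)[C@H](CC(=O)OC)C(=O)N1[C@@H](Cc2ccccc2)COC1=O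
F9 | step 12 | bis(2,3-trans lactone imide) | O=C1C[C@H](C(=O)N2[C@@H](Cc3ccccc3)COC2=O)[C@@H](c2cc(OC)c(OCc3ccccc3)c(c2)-c2cc(cc(OC)c2OCc2ccccc2)[C@H]2OC(=O)C[C@@H]2C(=O)N2[C@@H](Cc3ccccc3)COC2=O)O1
F10 | step 12 | bis[(2S,3S)-lactone acid] on the biaryl | O=C1C[C@H](C(=O)O)[C@@H](c2cc(OC)c(OCc3ccccc3)c(c2)-c2cc(cc(OC)c2OCc2ccccc2)[C@H]2OC(=O)C[C@@H]2C(=O)O)O1
F11 | step 12 | mixed bis-benzylated diacid (one vanillyl-type, one tosylated isovanillyl-type benzyl group) | O=C1[C@@H](Cc2ccc(OCc3ccccc3)c(OC)c2)[C@H](C(=O)O)[C@@H](c2cc(OC)c(OCc3ccccc3)c(c2)-c2cc(cc(OC)c2OCc2ccccc2)[C@H]2OC(=O)[C@@H](Cc3ccc(OC)c(OS(=O)(=O)c4ccc(C)cc4)c3)[C@@H]2C(=O)O)O1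
F12 | step 7 | α-carboxylated lactone, (2S,3S)-2-[4-(benzyloxy)-3-bromo-5-methoxyphenyl]-5-oxooxolane-3,4-dicarboxylic acid | O=C1C(C(=O)O)[C@H](C(=O)O)[C@@H](c2cc(OC)c(OCc3ccccc3)c(Br)c2)O1
F13 | step 7 | (2S,3S)-2-[4-(benzyloxy)-3-bromo-5-methoxyphenyl]-4-methylidene-5-oxooxolane-3-carboxylic acid | O=C1C(=C)[C@H](C(=O)O)[C@@H](c2cc(OC)c(OCc3ccccc3)c(Br)c2)O1
F14 | step 7 | spiro-epoxide of F13 (epoxide oxygen trans to the carboxyl group) | O=C1[C@]2(CO2)[C@H](C(=O)O)[C@@H](c3cc(OC)c(OCc4ccccc4)c(Br)c3)O1
F15 | step 7 | [4-(benzyloxy)-3-methoxyphenyl]magnesium bromide | Br[Mg]c1ccc(OCc2ccccc2)c(OC)c1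
F16 | step 7 | [4-methoxy-3-(tosyloxy)phenyl]magnesium chloride | Cl[Mg]c1ccc(OC)c(OS(=O)(=O)c2ccc(C)cc2)c1
F17 | step 7 | 5-bromo-2-methoxyphenyl 4-methylbenzenesulfonate | COc1ccc(Br)cc1OS(=O)(=O)c1ccc(C)cc1
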